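**Retrosynthetic overview**

- The target is (5S,9S,10S,13R,14S)-14-hydroxylabd-8(17)-en-15-yl acetate. The strategy rests on the 1,1-disubstituted C8=C17 exocyclic alkene of ring B standing next to the C9 methine. This pair is read as Markovnikov hydropalladation of a C8≡C17 alkyne followed by insertion of a C9=C11 alkene, so the C8–C9 bond is disconnected.
- Endgame, functional-group work only: C15 acetate ⇐ 14,15-diol ⇐ D-proline α-aminoxylation at C14 of the C15 aldehyde ⇐ removal of the C1 ketone of a 1-oxolabdane.
- Cyclization precursor: a ring A cyclohexanone with a butynyl arm on C5 and an (E)-alkenyl arm on C10, trans to each other ⇐ aldol dehydration ⇐ one-pot copper-catalysed asymmetric conjugate addition of a butynyl Grignard reagent to 2,4,4-trimethylcyclohexenone (sets C5) with anti aldol trapping (sets C10) by an aldehyde from (R)-citronellol (brings C13).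
- Ring order: ring A is bought as the enone; ring B is the only ring formed, in the key step.

Key step: step 6

Numbering: labdane numbering is used throughout (ring A = C1–C5, C10; ring B = C5–C10; C17 = methylene carbon on C8; C18, C19 = methyls on C4; C20 = methyl on C10; side chain C11–C15 on C9, C16 = methyl on C13). In the monocyclic ketones 7–10, ring positions 1, 2, 3, 4 are labdane C1, C10, C5, C4. TBS = tert-butyldimethylsilyl; DMP = Dess–Martin periodinane.

Assumption: the sense of induction of the copper–carbene catalyst on the hindered trimethylcyclohexenone is fixed by a small-scale correlation, and the ligand enantiomer that gives the 3S adduct is used.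

**Route**

Step 1
Reactants: 1 (R)-citronellol
Product: 2 tert-butyl{[(3R)-3,7-dimethyloct-6-en-1-yl]oxy}dimethylsilane
Conditions: TBSCl, imidazole, DMF, 0 °C to rt
Reagents that add atoms: tert-butyldimethylsilyl chloride, CC(C)(C)[Si](C)(C)Cl
Why: Imidazole-promoted silylation of the primary alcohol; the C3 stereocentre of citronellol (the future C13) is not involved.

Step 2
Reactants: 2 tert-butyl{[(3R)-3,7-dimethyloct-6-en-1-yl]oxy}dimethylsilane
Product: 3 (4R)-6-[(tert-butyldimethylsilyl)oxy]-4-methylhexanal
Conditions: O3, CH2Cl2, −78 °C; then PPh3, −78 °C to rt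
Reagents that add atoms: ozone, [O-][O+]=O
Why: Ozonolysis with reductive work-up cleaves the trisubstituted alkene to the aldehyde and acetone; the silyl ether and the methyl-bearing stereocentre, which is γ to the new aldehyde, are untouched.

Step 3
Reactants: 4 4-bromo-1-(trimethylsilyl)but-1-yne; 5 2,4,4-trimethylcyclohex-2-en-1-one; 3 (4R)-6-[(tert-butyldimethylsilyl)oxy]-4-methylhexanal
Product: 8 (2S,3S)-2-[(4R)-6-(tert-butyldimethylsilyloxy)-1-hydroxy-4-methylhexyl]-2,4,4-trimethyl-3-[4-(trimethylsilyl)but-3-yn-1-yl]cyclohexan-1-one (both carbinol epimers), via Grignard reagent 6 (not isolated), via magnesium enolate 7 (not isolated)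
Conditions: 4, Mg, Et2O, rt; then 5, Cu(OTf)2 (3 mol%), chiral N-mesityl-N′-(1-hydroxy-4-methylpent-2-yl)imidazolinium hexafluorophosphate (4 mol%), Et2O, −30 to 0 °C, slow addition of 6; then 3, −78 °C; aq NH4Cl
Reagents that add atoms: none
Why: Copper–carbene-catalysed asymmetric conjugate addition of the Grignard reagent (chosen because dialkylzincs are sluggish toward α-substituted enones) sets C3 by ligand control of the enone face, and the aldol addition of the resulting magnesium enolate to aldehyde 3 takes place anti to the new C3 substituent, which sets the quaternary C2 with methyl cis and the new chain trans to the butynyl arm; the carbinol centre forms as a mixture that step 4 removes.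

Step 4
Reactants: 8 aldol adduct
Product: 9 (2R,3S)-2-[(1E,4R)-6-(tert-butyldimethylsilyloxy)-4-methylhex-1-en-1-yl]-2,4,4-trimethyl-3-[4-(trimethylsilyl)but-3-yn-1-yl]cyclohexan-1-one
Conditions: Burgess reagent, benzene, rt to 60 °C
Reagents that add atoms: none
Why: Burgess dehydration: the sulfamate undergoes syn elimination with a hydrogen of the only neighbouring CH2 (the other neighbour is quaternary, so no conjugated isomer and no E1cB path exists), and the E alkene is expected from either carbinol epimer because the bulky ring carbon and the chain avoid each other in the cyclic transition state.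

Step 5
Reactants: 9 silylalkyne enone
Product: 10 (2R,3S)-3-(but-3-yn-1-yl)-2-[(1E,4R)-6-(tert-butyldimethylsilyloxy)-4-methylhex-1-en-1-yl]-2,4,4-trimethylcyclohexan-1-one
Conditions: K2CO3 (cat.), MeOH, rt
Reagents that add atoms: none
Why: Methanolysis of the alkynyl C–Si bond with catalytic carbonate; the silyl ether, the ketone (quaternary α-carbon, nothing to epimerize) and the alkene, which cannot move into conjugation, are unaffected.

Step 6
Reactants: 10 1,7-enyne ketone
Product: 11 (5S,9S,10S,13R)-15-[(tert-butyldimethylsilyl)oxy]labd-8(17)-en-1-one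
Conditions: Pd2(dba)3·CHCl3 (5 mol%), P(o-tol)3 (20 mol%), AcOH (2 equiv), Et3SiH (4 equiv, slow addition), toluene, rt to 50 °C
Reagents that add atoms: none
Why: Oxidative addition of acetic acid to zerovalent palladium furnishes H–Pd–OAc (divalent palladium), which hydropalladates the C8≡C17 triple bond in the Markovnikov sense (H to C17, Pd to C8); the C8 vinylpalladium then carbopalladates the C9=C11 alkene syn, making the C8–C9 bond, and Et3SiH converts the C11 alkylpalladium acetate into an alkylpalladium hydride that reductively eliminates the C11–H bond and returns zerovalent palladium. The closest known reaction is the palladium-hydride reductive cyclization of 1,6- and 1,7-enynes with a silane to methylenecycloalkanes. Ring B closes in the 6-exo-trig mode; the 7-endo mode would require C8 to bond to the distal carbon C11 and is disfavoured by the tether. The one new stereocentre, C9, is controlled by a chair-like transition state built on the chair of ring A, whose trans-diequatorial arms on C5 and C10 are already fixed: C11 lies pseudo-equatorial, on the face of the axial C10 methyl, which gives 9S and the trans-decalin. The step needs insertion to outrun silane reduction of the vinylpalladium, and hydride capture to outrun β-hydride elimination at C11: the quaternary C4 and C10 hold the two arms gauche and close, slow addition keeps the silane concentration low while the vinylpalladium cyclizes, and coordination of the new C8=C17 alkene to palladium on C11 occupies the site that β-hydride elimination needs. The ketone, the silyl ether and C13 are spectators.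

Step 7
Reactants: 11 silyl ether ketone
Product: 12 (5S,9S,10S,13R)-15-hydroxylabd-8(17)-en-1-one
Conditions: TBAF, THF, 0 °C to rt
Reagents that add atoms: none
Why: Fluoride cleavage of the primary silyl ether, done first so that the hot alkaline step that follows runs on a defined substrate.

Step 8
Reactants: 12 hydroxy ketone
Product: 14 (5S,9S,10S,13R)-labd-8(17)-en-15-ol, via hydrazone 13 (not isolated)
Conditions: N2H4·H2O, KOH, diethylene glycol, 130 °C then 200 °C, Ar
Reagents that add atoms: none
Why: Wolff–Kishner reduction in the Huang-Minlon mode through hydrazone 13; the ketone beside the quaternary C10 needs forcing conditions, but it has no epimerizable α-stereocentre, and the isolated C8=C17 alkene and the primary alcohol should tolerate hot KOH when air is excluded (no diimide).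

Step 9
Reactants: 14 (5S,9S,10S,13R)-labd-8(17)-en-15-ol
Product: 15 (5S,9S,10S,13R)-labd-8(17)-en-15-al
Conditions: DMP, CH2Cl2, 0 °C to rt
Reagents that add atoms: none
Why: Dess–Martin oxidation of the primary alcohol stops at the aldehyde and leaves the alkene alone; C13 is β to the carbonyl and cannot epimerize.

Step 10
Reactants: 15 (5S,9S,10S,13R)-labd-8(17)-en-15-al
Product: 17 (13R,14S)-14-(phenylaminooxy)labd-8(17)-en-15-ol, via aminoxy aldehyde 16 (not isolated)
Conditions: PhNO, D-proline (25 mol%), DMSO/CHCl3, 0 °C to rt; then NaBH4, MeOH, 0 °C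
Reagents that add atoms: nitrosobenzene, O=Nc1ccccc1
Why: Proline-catalysed α-aminoxylation (enamine catalysis): the carboxylic acid of the D-proline enamine directs the oxygen of nitrosobenzene to one face of C14, which should give 14S (L-proline gives the R series with simple aldehydes), the catalyst overriding the small bias of the C13 methyl; NaBH4 reduces the labile α-aminoxy aldehyde 16 in the same flask.

Step 11
Reactants: 17 (13R,14S)-14-(phenylaminooxy)labd-8(17)-en-15-ol
Product: 18 (5S,9S,10S,13R,14S)-labd-8(17)-ene-14,15-diol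
Conditions: Zn, AcOH, THF, rt
Reagents that add atoms: none
Why: Zinc in acetic acid reductively cleaves the weak N–O bond to the diol and aniline; the C14–O bond is not touched, so the configuration is kept, and the alkene is inert.

Step 12
Reactants: 18 (5S,9S,10S,13R,14S)-labd-8(17)-ene-14,15-diol
Product: 19 (5S,9S,10S,13R,14S)-14-hydroxylabd-8(17)-en-15-yl acetate (target)
Conditions: AcCl (1.05 equiv), 2,4,6-collidine, CH2Cl2, −78 °C
Reagents that add atoms: acetyl chloride, CC(=O)Cl
Why: Selective acylation of the primary hydroxyl of a 1,2-diol with acetyl chloride and a hindered pyridine base at low temperature; the secondary C14 hydroxyl, flanked by the C13 branch, should react much more slowly.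

**Compound list**

1 | (R)-citronellol, (3R)-3,7-dimethyloct-6-en-1-ol | C[C@H](CCC=C(C)C)CCO | starting material
2 | tert-butyl{[(3R)-3,7-dimethyloct-6-en-1-yl]oxy}dimethylsilane | C[C@H](CCC=C(C)C)CCO[Si](C)(C)C(C)(C)C | intermediate
3 | (4R)-6-[(tert-butyldimethylsilyl)oxy]-4-methylhexanal | C[C@H](CCC=O)CCO[Si](C)(C)C(C)(C)C | intermediate
4 | 4-bromo-1-(trimethylsilyl)but-1-yne | C[Si](C)(C)C#CCCBr | starting material
5 | 2,4,4-trimethylcyclohex-2-en-1-one | CC1=CC(C)(C)CCC1=O | starting material
6 | [4-(trimethylsilyl)but-3-yn-1-yl]magnesium bromide | C[Si](C)(C)C#CCC[Mg]Br | intermediate (not isolated)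
7 | bromomagnesium (3S)-2,4,4-trimethyl-3-[4-(trimethylsilyl)but-3-yn-1-yl]cyclohex-1-en-1-olate | C[Si](C)(C)C#CCC[C@H]1C(C)(C)CCC(O[Mg]Br)=C1C | intermediate (not isolated)
8 | (2S,3S)-2-[(4R)-6-(tert-butyldimethylsilyloxy)-1-hydroxy-4-methylhexyl]-2,4,4-trimethyl-3-[4-(trimethylsilyl)but-3-yn-1-yl]cyclohexan-1-one, carbinol centre as a mixture; ring methyl on C2 cis and hydroxyalkyl chain trans to the butynyl arm on C3 | C[Si](C)(C)C#CCC[C@H]1C(C)(C)CCC(=O)[C@]1(C)C(O)CC[C@@H](C)CCO[Si](C)(C)C(C)(C)C | intermediate
9 | (2R,3S)-2-[(1E,4R)-6-(tert-butyldimethylsilyloxy)-4-methylhex-1-en-1-yl]-2,4,4-trimethyl-3-[4-(trimethylsilyl)but-3-yn-1-yl]cyclohexan-1-one | C[Si](C)(C)C#CCC[C@H]1C(C)(C)CCC(=O)[C@]1(C)/C=C/C[C@@H](C)CCO[Si](C)(C)C(C)(C)C | intermediate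
10 | (2R,3S)-3-(but-3-yn-1-yl)-2-[(1E,4R)-6-(tert-butyldimethylsilyloxy)-4-methylhex-1-en-1-yl]-2,4,4-trimethylcyclohexan-1-one, arms trans (key-step precursor) | C#CCC[C@H]1C(C)(C)CCC(=O)[C@]1(C)/C=C/C[C@@H](C)CCO[Si](C)(C)C(C)(C)C | intermediate
11 | (5S,9S,10S,13R)-15-[(tert-butyldimethylsilyl)oxy]labd-8(17)-en-1-one, trans-decalin with C1 ketone, C8 exocyclic methylene, 9β side chain (key-step product) | C=C1CC[C@H]2C(C)(C)CCC(=O)[C@]2(C)[C@H]1CC[C@@H](C)CCO[Si](C)(C)C(C)(C)C | intermediate
12 | (5S,9S,10S,13R)-15-hydroxylabd-8(17)-en-1-one | C=C1CC[C@H]2C(C)(C)CCC(=O)[C@]2(C)[C@H]1CC[C@@H](C)CCO | intermediate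
13 | C1 hydrazone of 12 | C=C1CC[C@H]2C(C)(C)CCC(=NN)[C@]2(C)[C@H]1CC[C@@H](C)CCO | intermediate (not isolated)
14 | (5S,9S,10S,13R)-labd-8(17)-en-15-ol | C=C1CC[C@H]2C(C)(C)CCC[C@]2(C)[C@H]1CC[C@@H](C)CCO | intermediate
15 | (5S,9S,10S,13R)-labd-8(17)-en-15-al | C=C1CC[C@H]2C(C)(C)CCC[C@]2(C)[C@H]1CC[C@@H](C)CC=O | intermediate
16 | (5S,9S,10S,13R,14S)-14-(phenylaminooxy)labd-8(17)-en-15-al | C=C1CC[C@H]2C(C)(C)CCC[C@]2(C)[C@H]1CC[C@@H](C)[C@H](ONc1ccccc1)C=O | intermediate (not isolated)
17 | (5S,9S,10S,13R,14S)-14-(phenylaminooxy)labd-8(17)-en-15-ol | C=C1CC[C@H]2C(C)(C)CCC[C@]2(C)[C@H]1CC[C@@H](C)[C@H](ONc1ccccc1)CO | intermediate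
18 | (5S,9S,10S,13R,14S)-labd-8(17)-ene-14,15-diol | C=C1CC[C@H]2C(C)(C)CCC[C@]2(C)[C@H]1CC[C@@H](C)[C@H](O)CO | intermediate
19 | (5S,9S,10S,13R,14S)-14-hydroxylabd-8(17)-en-15-yl acetate | C=C1CC[C@H]2C(C)(C)CCC[C@]2(C)[C@H]1CC[C@@H](C)[C@H](O)COC(C)=O | target

**Step count**

Total: 12 steps. Longest linear sequence: 12 steps, from (R)-citronellol 1 to 19; the branch from 4 and 5 joins at step 3 and runs 10 steps.

**Steps most likely to fail**

1. Step 6 (key step). The silane may reduce the C8 vinylpalladium before it inserts the hindered C9=C11 alkene, β-hydride elimination may compete at C11, or insertion may go through the other alkene rotamer and give the C9 epimer. Fallback, from 10 back to 11: a tin-hydride radical enyne cyclization. Bu3SnH (slow addition) and AIBN in benzene at 80 °C add a stannyl radical to C17; the C8 vinyl radical closes ring B 6-exo onto C9 through the same chair, and the C11 radical takes hydrogen from the stannane. This should give (5S,9R,10S,13R)-15-(tert-butyldimethylsilyloxy)-17-(tributylstannyl)labd-8(17)-en-1-one F1. Stirring with wet silica gel in CH2Cl2 cleaves the vinyl C–Sn bond (protodestannylation) and returns 11.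

2. Step 3. The 1,4-addition to the doubly hindered enone may be slow, so that 1,2-addition competes, or face selection by the catalyst may be poor. Fallback, from 4 (through 6) and 3 back to 8: the butynyl group is put on the α-unsubstituted enone, where dialkylzinc–phosphoramidite catalysis is well behaved, and the methyl is added afterwards.
   - Grignard reagent 6 and ZnCl2 (0.5 equiv, magnesium salts removed with 1,4-dioxane) give bis[4-(trimethylsilyl)but-3-yn-1-yl]zinc F2.
   - With Cu(OTf)2 and a BINOL-derived bis(1-phenylethyl)amine phosphoramidite in toluene at −30 °C, this adds to purchased 4,4-dimethylcyclohex-2-en-1-one F3, and TMSOTf traps the zinc enolate as (3R)-trimethyl({4,4-dimethyl-3-[4-(trimethylsilyl)but-3-yn-1-yl]cyclohex-1-en-1-yl}oxy)silane F4.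
   - MeLi then MeI give (2R,3R)-2,4,4-trimethyl-3-[4-(trimethylsilyl)but-3-yn-1-yl]cyclohexan-1-one F5.
   - TMSCl, NaI and Et3N in MeCN give the more substituted silyl enol ether, (3S)-trimethyl({2,4,4-trimethyl-3-[4-(trimethylsilyl)but-3-yn-1-yl]cyclohex-1-en-1-yl}oxy)silane F6.
   - Mukaiyama aldol of this enol ether with 3 (TiCl4, CH2Cl2, −78 °C) should enter anti to the butynyl group and give 8.

3. Step 8. Hydrazone formation at the ketone flanked by the quaternary C10 may be incomplete, or the C8=C17 alkene may migrate in hot alkali. Fallback, from 11 back to 14: a Barton–McCombie deoxygenation. LiAlH4 in THF reduces 11 to (5S,9S,10S,13R)-15-(tert-butyldimethylsilyloxy)labd-8(17)-en-1-ol F7 (either C1 epimer serves). NaH, CS2 and MeI give its O-(S-methyl dithiocarbonate) F8. Bu3SnH and AIBN in toluene at 110 °C remove the C1 oxygen to give (5S,9S,10S,13R)-15-(tert-butyldimethylsilyloxy)labd-8(17)-ene F9, and TBAF in THF then gives 14.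

**Further compounds**

F1 | step 6 | (5S,9R,10S,13R)-15-(tert-butyldimethylsilyloxy)-17-(tributylstannyl)labd-8(17)-en-1-one | CCCC[Sn](CCCC)(CCCC)C=C1CC[C@H]2C(C)(C)CCC(=O)[C@]2(C)[C@H]1CC[C@@H](C)CCO[Si](C)(C)C(C)(C)C
F2 | step 3 | bis[4-(trimethylsilyl)but-3-yn-1-yl]zinc | C[Si](C)(C)C#CCC[Zn]CCC#C[Si](C)(C)C
F3 | step 3 | 4,4-dimethylcyclohex-2-en-1-one | CC1(C)C=CC(=O)CC1
F4 | step 3 | (3R)-trimethyl({4,4-dimethyl-3-[4-(trimethylsilyl)but-3-yn-1-yl]cyclohex-1-en-1-yl}oxy)silane | C[Si](C)(C)C#CCC[C@H]1C(C)(C)CCC(O[Si](C)(C)C)=C1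
F5 | step 3 | (2R,3R)-2,4,4-trimethyl-3-[4-(trimethylsilyl)but-3-yn-1-yl]cyclohexan-1-one | C[Si](C)(C)C#CCC[C@H]1C(C)(C)CCC(=O)[C@@H]1C
F6 | step 3 | (3S)-trimethyl({2,4,4-trimethyl-3-[4-(trimethylsilyl)but-3-yn-1-yl]cyclohex-1-en-1-yl}oxy)silane | C[Si](C)(C)C#CCC[C@H]1C(C)(C)CCC(O[Si](C)(C)C)=C1C
F7 | step 8 | (5S,9S,10S,13R)-15-(tert-butyldimethylsilyloxy)labd-8(17)-en-1-ol | C=C1CC[C@H]2C(C)(C)CCC(O)[C@]2(C)[C@H]1CC[C@@H](C)CCO[Si](C)(C)C(C)(C)C
F8 | step 8 | O-[(5S,9S,10S,13R)-15-(tert-butyldimethylsilyloxy)labd-8(17)-en-1-yl] S-methyl carbonodithioate | C=C1CC[C@H]2C(C)(C)CCC(OC(=S)SC)[C@]2(C)[C@H]1CC[C@@H](C)CCO[Si](C)(C)C(C)(C)C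
F9 | step 8 | (5S,9S,10S,13R)-15-(tert-butyldimethylsilyloxy)labd-8(17)-ene | C=C1CC[C@H]2C(C)(C)CCC[C@]2(C)[C@H]1CC[C@@H](C)CCO[Si](C)(C)C(C)(C)C
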